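In fractions of the charge, substrate lost turned into mono adduct or double product, so I took mono adduct as the balance of the other two. Reagent was spent once for each mono adduct and twice for each double product.

| flask | substrate | reagent | remark | time |
|---|---|---|---|---|
| dawn | 0.27 M | 0.40 M | run made earlier |  |
| dusk | 0.60 M | 0.40 M | run made earlier |  |
| summer | 0.40 M | 0.80 M | run made earlier |  |
| flask | 0.40 M | 0.400 M |  | 10 h |

| run | time / h | double product / % | substrate / % |
|---|---|---|---|
| dawn | 1.00 | 1.5 | 87.0 |
| dawn | 2.00 | 6.1 | 76.2 |
| dawn | 3.00 | 10.9 | 67.5 |
| dawn | 6.00 | 22.5 | 52.9 |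
| dawn | 12.0 | 36.7 | 38.2 |
| dusk | 1.00 | 1.9 | 87.2 |
| dusk | 3.00 | 6.9 | 73.0 |
| dusk | 6.00 | 13.4 | 63.0 |
| dusk | 8.00 | 14.8 | 60.8 |
| dusk | 12.0 | 18.3 | 56.6 |
| summer | 2.50 | 20.9 | 54.6 |
| summer | 5.00 | 39.6 | 36.3 |
| summer | 8.00 | 54.3 | 27.3 |
| summer | 10.0 | 59.7 | 22.1 |
| summer | 12.0 | 64.4 | 18.8 |

(readings scatter by 0.5 percentage points)



1. amount of double product in percent of the substrate charged, at 30 min, 2.5 h and 10 h

I carried one number from these runs. In the summer run between 2.50 h and 5.00 h, I took double product gained over substrate lost and multiplied by substrate over mono adduct, which gave 1.91. This reading is the selectivity factor, how many times faster a given amount of mono adduct takes reagent than the same amount of substrate. Reagent cancels from it, so it ties the amounts to one another without a clock.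

Then I built the ladder for the flask. Dawn had the flask's reagent charge and fell to 87.0% substrate in 1.00 h, so substrate's half-time read about 4.98 h. Mono adduct's was shorter, about 2.60 h, so mono adduct had to stop rising once it stood at substrate divided by 1.91. On my reckoning that came at substrate 49.1%, with mono adduct 25.7% and double product 25.2%. The flask's substrate charge lay between dawn and dusk, which stood at 38.2% and 56.6% substrate after 12.0 h, so I placed that point near 10 h and committed to about 25.2%.

The forecast held that “The losses fit two consecutive second-order steps” and gave 0.5%, 6.2% and 25.5%, the last slightly above mine.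

The flask gave 0.468%, 6.70% and 25.2%, right within the tolerance.

    substrate + reagent → mono adduct + by-product (k = 0.00631 /M/min)
    reagent + mono adduct → double product + by-product (k = 0.0120 /M/min)
    reagent ⇌ dormant form (K = 1.33, k = 2.17 × 10⁻⁴ /min)

At 10.0 h the flask held 49.0% substrate and 25.8% mono adduct, with mono adduct made 0.999 times as fast as it was used up. The selectivity factor times mono adduct over substrate gives 1.01 for the same moment. In the dusk run, substrate stood at 56.6% after 12.0 h, and 1.91 puts double product there at 18.3%; the reading was 18.3%.

The earlier runs and the new flask come from a simulation for an exercise; the scatter is artificial.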